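Readings and results are simulated with constants of no real substance; the scatter is artificial.

At late times a flask holds what its ligand has paid for. Each exchange takes one incoming ligand, so the complex with one exchanged plus twice the complex with two exchanged, which I call the account, is drawn from the charge.

| setting | winter | midnight | oak | larch | maple | ash |
|---|---|---|---|---|---|---|
| starting complex | 0.060 M | 0.060 M | 0.060 M | 0.060 M | 0.060 M | 0.060 M |
| incoming ligand | 1 equiv | 2.3 equiv | 0.900 equiv | 1.80 equiv | 1.80 equiv | 0.900 equiv |
| temperature | 20 °C | 45 °C | 25 °C | 25 °C | 65 °C | 65 °C |
| remark | run made earlier | run made earlier |  |  |  |  |
| time |  |  | 2.0 min | 2.0 min | 2.0 min | 2.0 min |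

In oak and ash that account can go no higher than 90.0% of the starting complex charged. I call this the ligand ceiling, the incoming ligand charged over the starting complex charged, and I carry it. Incoming ligand is the limiting reagent for the first exchange in those two flasks, but not in larch and maple, where it covers the first exchange and not both. If each step goes as written, its rate is proportional to the incoming ligand and to the complex it acts on.

| run | time / s | complex with one exchanged / % | starting complex / % |
|---|---|---|---|
| winter | 10.0 | 2 | 97 |
| winter | 12.0 | 3 | 97 |
| winter | 25.0 | 6 | 97 |
| winter | 60.0 | 9 | 87 |
| midnight | 10.0 | 24 | 71 |
| midnight | 15.0 | 34 | 62 |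
| midnight | 20.0 | 37 | 53 |

(each reading ± 2 percentage points)

Winter still holds 87% of starting complex after 60.0 s, while midnight, hotter and with more ligand, holds 53% after 20.0 s. But midnight's last line also lacks 10.0% of its balance, with a scatter of 2 percentage points on each reading, so the second exchange seems to run while starting complex remains. Maple has ligand to go on to the second exchange, ash has its ceiling, and oak is as cool as larch with half its ligand. So I commit to ash first and oak last, and I leave the middle open.

* all flasks from highest to lowest amount of complex with one exchanged, in percent of the starting complex charged, at 2.0 min (oak / larch / maple / ash)
* the amount of complex with one exchanged, in percent of the starting complex charged of the flask you put first, at 2.0 min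
* the amount of complex with one exchanged, in percent of the starting complex charged of the flask you put last, at 2.0 min

- complex with one exchanged is meant together with its crystals
- solid, in amounts per volume of the solution: crystals
- what may be going on: starting complex + incoming ligand -> leaving ligand + complex with one exchanged; complex with one exchanged + incoming ligand -> leaving ligand + complex with two exchanged; crystals <-> complex with one exchanged

The forecast gives ash > larch > maple > oak, with 47% on top and 25% at the bottom, and says of the crystals: “Solubility is unknown, so I ignore them”.

The flasks give ash > maple > larch > oak, with 64.8% in ash and 20.9% in oak.

    starting complex + incoming ligand → leaving ligand + complex with one exchanged (k = 0.0497 L mol⁻¹ s⁻¹, Ea = 65.0 kJ mol⁻¹)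
    complex with one exchanged + incoming ligand → leaving ligand + complex with two exchanged (k = 0.0686 L mol⁻¹ s⁻¹, Ea = 40.0 kJ mol⁻¹)
    crystals ⇌ complex with one exchanged, rate k3*(cs3 - [complex with one exchanged]) while solid is left; crystals form when [complex with one exchanged] > cs3 (solubility = 4.10 mM, k = 0.0600 s⁻¹)
    (constants at 25 °C)

Ash stands 18 points above the forecast, and after 2.00 min its account comes to 87.0% against the ceiling of 90.0%, with 3.31% of its ligand left. The neighbouring flask is ash with 0.230 equiv of incoming ligand, so its ceiling is 23.0%, lower than ash's. It holds 21.2% of complex with one exchanged and 0.882% of complex with two exchanged, an account of 23.0%. Of its ligand 0.12% is left, and 78% of its starting complex is still there.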